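Readings and results were computed for an exercise, and the scatter is random.

Cedar, charged with more reagent than alder, goes on gaining bis adduct for longer: between 1.00 h and 2.50 h cedar adds 4.7 percentage points and alder 0.1 points, which is less than the scatter of a reading.

all flasks: substrate 0.68 M

|  | reagent | remark | time |
|---|---|---|---|
| alder | 0.74 equiv | run made earlier |  |
| cedar | 4 equiv | run made earlier |  |
| autumn | 0.500 equiv |  | 2.5 h |
| noon | 2.50 equiv |  | 2.5 h |
| dusk | 3.00 equiv |  | 2.5 h |

| run | time / h | bis adduct / % | single product / % |
|---|---|---|---|
| alder | 0.200 | 6.7 | 24.8 |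
| alder | 0.500 | 8.0 | 25.9 |
| alder | 1.00 | 8.2 | 26.7 |
| alder | 2.50 | 8.3 | 26.1 |
| cedar | 0.200 | 53.1 | 25.7 |
| cedar | 0.500 | 68.7 | 18.1 |
| cedar | 1.00 | 75.8 | 15.2 |
| cedar | 2.50 | 80.5 | 12.1 |

(scatter of a reading: 0.3 percentage points)



* how much bis adduct is there at the end, in percent of the substrate charged: for each flask in turn (autumn, noon, dusk)

Both runs climb the same ladder of times. On the first rung, at 0.200 h, alder already holds 6.7% bis adduct of its final 8.3%, and cedar 53.1% of its final 80.5%. On a later rung, at 1.00 h, alder stands still while cedar creeps on. We take each addition to be first order in reagent, so reagent is the concentration to watch, and on the top rung, at 2.5 h, a flask reads as an account of where its reagent went.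

So we carry the found share: the fraction of the reagent charge that the final readings show bound, with single product counted once and bis adduct twice. It reads 57.7% in alder and 43.3% in cedar. A straight line in the charge gives noon 49.9% and dusk 47.7%. A crude line for single product gives noon 18.5%. Subtracting and halving, our figure for noon is 53.1% bis adduct, and the same steps give dusk 63.4%. Autumn lies outside the two runs, so we commit to no figure there.

The forecast says 4.1%, 51% and 63%, with its noon value below our figure for noon, and holds that “all three are essentially finished”.

The flasks give 3.91%, 56.3% and 67.1%.

    substrate + reagent → single product (k = 0.00300 M⁻¹ s⁻¹)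
    substrate + reagent → other mono adduct (k = 0.00260 M⁻¹ s⁻¹)
    reagent + single product → bis adduct (k = 0.00160 M⁻¹ s⁻¹)
    reagent + other mono adduct → bis adduct (k = 0.00220 M⁻¹ s⁻¹)
    2 reagent → homo dimer (k = 9.40 × 10⁻⁴ M⁻¹ s⁻¹)

In noon the substrate went 52.1% through single product and 45.2% through other mono adduct, a species no reading showed. With noon's concentrations as charged, the half-life of other mono adduct by its step to bis adduct alone is 0.051 h, shorter than the 0.071 h of single product. Noon's found share comes to 54.9%, above the 49.9% of our straight line. In dusk it comes to 51.3%, against 47.7% on the line.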